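## Structural features

The target 22 consists of two benzenoid units joined by one diaryl ether oxygen. Ring A is the carbocycle of a 3-pentyl-1H-isochromen-1-one (C1 lactone carbonyl, O2, C3 with the pentyl chain, C4–H, C4a, C5–H, C6–OH, C7–H, C8–O–aryl, C8a). Ring B is an olivetolic acid unit, labelled here from the ether carbon: C1' ether carbon, C2' OH, C3' H, C4' OH, C5' CO2H, C6' pentyl. There is no stereocentre and no stereogenic double bond, so nothing stereochemical stands next to anything; the problem is regiochemistry and the timing of functional groups. The ether oxygen lies between two fully substituted carbons (C8 is peri to the lactone carbonyl, C1' is flanked by the pentyl group and the C2' oxygen), so coupling two finished arenes at this bond is the least attractive option. Ring B is a 2,4-dihydroxybenzoic acid that can lose CO2 under heat or protic acid and has a very nucleophilic C3'–H. The enol lactone opens with hydroxide and its C3=C4 bond can be hydrogenated. Ring A has three contiguous substituents (C8–O, C8a–C1, C4a–C4) plus a meta oxygen at C6, a pattern that electrophilic substitution does not deliver. The key step uses this pattern directly: C5–C8 with the oxygens at C6 and C8 correspond to a 1-aryloxy-3-silyloxycyclohexa-1,3-diene, and C8a/C4a with the C1 ester and the C4–C3–pentyl chain correspond to the ester-bearing triple bond of a deca-2,4-diynoate.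

## Logic of the disconnections

**22 ⇒ 21.** The bonds cut are the three O–CH2Ph bonds of ring B (two ethers, one ester). Methyl groups on ring B would be the obvious masking, but removing two aryl methyl ethers and a doubly ortho-substituted methyl ester needs long exposure to strong Lewis acid or hot nucleophiles. Under those conditions the resorcylic acid of 22 could decarboxylate or the lactone could open. Benzyl groups leave at low temperature with a Lewis acid and a cation scavenger, so all of ring B is unmasked in one mild operation. The forward step must spare the enol lactone, the diaryl ether and the nucleophilic C3'–H.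

**21 ⇒ 19 (through 20).** The bonds cut are the O2–C3 lactone bond and the O–Si bond at C6. The lactone is the retron of an ester oxygen adding across an ortho alkyne, which reduces the heterocycle to an ester and an alkynyl group on adjacent ring A carbons. The forward step needs 6-endo-dig closure onto the pentyl-bearing alkyne carbon and loss of the ester methyl, with the remote benzyl ester untouched.

**19 ⇒ 12 + 17.** The bonds cut are C8–C8a and C4a–C5, and a two-carbon bridge is added back across C5 and C8. This gives ring A with all four substituents in one operation, with the hindered ether already present. An open-chain aryloxy(silyloxy)butadiene would aromatise by expelling the aryloxide; a cyclic diene holds the aryloxy group at a bridgehead, so ethene is lost instead. The forward step needs the ester next to the ether carbon, reaction at the ester-conjugated triple bond only, and thermal robustness of both partners.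

**17 ⇒ 15 ⇒ 13 + 14.** The bonds cut are C1–C2 of 17 (acylation of a diynide) and C3–C4 of 17 (made as an sp2–sp bond, the second triple bond arising by dehydrochlorination). Direct sp–sp coupling of a 3-halopropiolate with 13 would expose an ynoate to the primary amine of the coupling medium, which adds to such acceptors. The chosen path needs two steps from commercial materials. It demands mono-coupling of 14 and an anti elimination, which the Z geometry of 15 provides.

**12 ⇒ 10 ⇒ 7 + 9, and 9 ⇒ 8.** The bonds cut are the enol O–Si bond and the vinyl carbon–oxygen bond that becomes C8–O. Addition–elimination of a phenoxide on a vinylogous acid chloride tolerates a phenol flanked on both sides, which a metal-catalysed coupling of two hindered arenes does not. The forward steps need kinetic deprotonation at the methylene that becomes C5, and careful handling of a hydrolytically sensitive diene.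

**7 ⇒ 5 ⇒ 3 ⇒ 2 ⇒ 1.** The bonds cut are C1'–O (from C–Br through C–B), C5'–CO2 (acylation of an aryllithium), two C–Br bonds and two O–benzyl bonds. The two positions flanking the pentyl chain of 1 are exactly C1' and C5'. Because 3 has a mirror plane, exchanging either bromine gives the same product, so ring B is reached in four steps without isomer separation. The forward steps need both brominations to go ortho to the chain, a single bromine–lithium exchange, and a C–Br to C–OH conversion that spares the benzyl ester.

## Other disconnections considered

**Alternative 1:** Ring B is cut at C5'–C6' and C3'–C4' and built in reduced form. The forward key step is a Michael addition of dimethyl malonate A3 to the α-aryloxy enone A2, then Claisen (Dieckmann-type) closure of the methyl ketone enolate onto a malonate ester. This gives the cyclohexanedione ester A1 (racemic, trans), which is aromatised later.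
- **In favour:** it uses cheap acyclic materials and a classical condensation at moderate temperature. The positions of ester, pentyl and oxygens on ring B are fixed by connectivity; on this point it is better than the chosen plan, whose ring B relies on directing effects in a bromination.
- **Against:** the α-aryloxy group makes the enone less electrophilic and more hindered. The later dehydrogenation needs a halogenating or oxidising reagent in the presence of an electron-rich bromo(methoxy)phenyl ether and an α-aryloxy ketone, so halogenation of the wrong ring or loss of aryloxide are plausible. Two stereocentres are made only to be erased. Ring A arrives as a 2-bromo-5-methoxyphenyl group lacking C1 and the C4a substituent, so a carbonylation at C8a, a C–H functionalisation at the unactivated C4a position and lactone formation remain.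
- **Comparison:** structurally it solves ring B, which the chosen plan gets from 1 in four steps, and leaves the harder ring A open. Mechanistically the ionic condensation is at least as reliable as a thermal cycloaddition. In step economy it is clearly longer after its key step.

**Alternative 2:** Ring A is cut at C5–C6 and grown onto a finished pyranone. The forward key step treats the pyranone A5 (4-methyl group, β-aryloxyacrylate at C3) with a lithium amide base. The vinylogous enolate of the methyl group attacks the acrylate ester, and tautomerisation gives the phenol A4.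
- **In favour:** the complete isocoumarin with free C6–OH comes out of the key step, with no silyl group and no separate lactonisation. The endgame is shorter than in the chosen plan; on this point it is better. Regiochemistry of ring closure is fixed by connectivity, which is the equal or better of an orbital-controlled cycloaddition, and the temperature is low.
- **Against:** A5 is the difficulty. It needs a fully substituted β-aryloxyacrylate with the ester cis to the pyranone, attached to a base-sensitive ring, presumably made by adding the hindered ring B phenol to a pyranonyl alkynoate with uncertain geometry. The α-methylene of the 6-pentyl chain is also vinylogously acidic and competes for base, and the pyranone can be opened by nucleophiles. A4 carries methyl ethers and a methyl ester on ring B, so the harsh unmasking returns, although that masking could be changed there as here.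
- **Comparison:** both plans make ring A last with the ether in place, so they are equal on structure. In step economy it saves about two steps after the key step but spends more before it on a precursor with little precedent.

**Alternative 3:** Ring B is cut at C4'–C5' and C1'–C6'. The forward key step is a [4+2] addition of the aryloxy silyl ketene acetal diene A7 to methyl oct-2-ynoate A8. The adduct loses methanol and the silyl group to give the aromatic ester A6.
- **In favour:** it is the same logic as the chosen plan (oxygenated diene plus ynoate gives a resorcylate with the ether in place), so it is equal in concept. Aromatisation needs no gas extrusion, the ynoate is commercial, and A6 has its two ring B oxygens differentiated, a point on which it is better.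
- **Against:** a β-alkyl ynoate is a weaker dienophile than 17, whose second triple bond lowers the LUMO. The open-chain diene is not locked s-cis, is very moisture-sensitive and thermally labile, and needs its aryloxy terminus outward (3Z). The C1'–C6' bond joins an aryloxy-bearing terminus to the pentyl-bearing alkyne carbon, which is sterically loaded. As in alternative 1, ring A arrives only as a 2-bromo-5-methoxyphenyl group.
- **Comparison:** it builds the ring that is cheaply available from 1 and leaves ring A to a longer sequence than the two steps that follow the chosen key step.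

Key step: step 10

Remark: 22 has no stereocentre; the only stereocentres on the route are the two bridgeheads of the unisolated, racemic adduct 18, which vanish with the ethene.
Remark: locants in compound names follow benzoate numbering (carboxyl carbon = 1); the primed atom labels above count from the ether carbon.

## Route

Step 1
Reactants: 1 olivetol (5-pentylbenzene-1,3-diol)
Product: 2 1,3-bis(benzyloxy)-5-pentylbenzene
Conditions: BnBr (2.3 equiv), K2CO3, DMF, rt to 50 °C
Reagents that add atoms: benzyl bromide, BrCc1ccccc1
Why: Williamson etherification of both phenols; K2CO3 in a dipolar solvent favours O- over C-alkylation of the resorcinol.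

Step 2
Reactants: 2 1,3-bis(benzyloxy)-5-pentylbenzene
Product: 3 1,5-bis(benzyloxy)-2,4-dibromo-3-pentylbenzene
Conditions: NBS (2.05 equiv), MeCN, 0 °C to rt, dark
Reagents that add atoms: N-bromosuccinimide, O=C1CCC(=O)N1Br
Why: Electrophilic aromatic bromination; each position next to the pentyl chain is para to one benzyloxy group and ortho to the other, whereas the position between the two benzyloxy groups is shielded on both sides, so both bromines should enter beside the chain, as is usual for 5-alkylresorcinol diethers.

Step 3
Reactants: 3 1,5-bis(benzyloxy)-2,4-dibromo-3-pentylbenzene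
Product: 5 benzyl 4,6-bis(benzyloxy)-3-bromo-2-pentylbenzoate, via aryllithium 4 (not isolated)
Conditions: n-BuLi (1.0 equiv), THF, −78 °C; then transfer into ClCO2Bn (1.5 equiv), THF, −78 °C to rt
Reagents that add atoms: benzyl chloroformate, O=C(Cl)OCc1ccccc1; n-butyllithium, [Li]CCCC (its lithium is found only in 4)
Why: Bromine–lithium exchange is faster than any deprotonation at −78 °C and, by the symmetry of 3, gives one aryllithium; inverse addition to the chloroformate and the two ortho substituents of the new ester prevent a second addition.

Step 4
Reactants: 5 benzyl 4,6-bis(benzyloxy)-3-bromo-2-pentylbenzoate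
Product: 7 benzyl 4,6-bis(benzyloxy)-3-hydroxy-2-pentylbenzoate, via pinacol boronate 6 (not isolated)
Conditions: B2pin2, Pd2(dba)3 (2 mol %), XPhos (8 mol %), KOAc, dioxane, 100 °C; then 30% H2O2, aq NaHCO3, THF, 0 °C to rt
Reagents that add atoms: bis(pinacolato)diboron, CC1(C)OB(OC1(C)C)B1OC(C)(C)C(C)(C)O1 (its boron is found only in 6); hydrogen peroxide, OO
Why: Miyaura borylation with a bulky biarylphosphine ligand, which is the usual answer to doubly ortho-substituted aryl halides, followed by oxidative C–B to C–O migration; the conditions are neutral to weakly basic, so the hindered benzyl ester survives.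

Step 5
Reactants: 8 cyclohexane-1,3-dione
Product: 9 3-chlorocyclohex-2-en-1-one
Conditions: (COCl)2, DMF (cat.), CH2Cl2, 0 °C to rt
Reagents that add atoms: oxalyl chloride, O=C(Cl)C(=O)Cl
Why: The enol of the dione is a vinylogous acid and is converted into the vinylogous acid chloride by the Vilsmeier-type chlorinating species, with loss of CO, CO2 and HCl.

Step 6
Reactants: 7 benzyl 4,6-bis(benzyloxy)-3-hydroxy-2-pentylbenzoate; 9 3-chlorocyclohex-2-en-1-one
Product: 10 benzyl 4,6-bis(benzyloxy)-3-[(3-oxocyclohex-1-en-1-yl)oxy]-2-pentylbenzoate
Conditions: Cs2CO3, MeCN, 60 °C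
Reagents that add atoms: none
Why: Conjugate addition of the phenoxide to the β-chloroenone and loss of chloride (addition–elimination at a vinylogous acyl carbon); the unhindered electrophilic carbon accepts a phenoxide flanked on both sides.

Step 7
Reactants: 10 benzyl 4,6-bis(benzyloxy)-3-[(3-oxocyclohex-1-en-1-yl)oxy]-2-pentylbenzoate
Product: 12 benzyl 4,6-bis(benzyloxy)-3-{[3-(tert-butyldimethylsilyloxy)cyclohexa-1,3-dien-1-yl]oxy}-2-pentylbenzoate, via lithium dienolate 11 (not isolated)
Conditions: LiN(iPr)2 (1.1 equiv), THF, −78 °C; then TBSCl, DMPU, −78 °C to 0 °C; non-aqueous work-up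
Reagents that add atoms: tert-butyldimethylsilyl chloride, CC(C)(C)[Si](C)(C)Cl; lithium diisopropylamide, [Li]N(C(C)C)C(C)C (its lithium is found only in 11)
Why: Kinetic α′-deprotonation of a vinylogous ester (Stork–Danheiser-type enolisation) gives the cross-conjugated dienolate, which is silylated on oxygen; the α′-protons are far more acidic than the benzylic protons of ring B, and the hindered ester has no α-hydrogen.

Step 8
Reactants: 13 hept-1-yne; 14 (Z)-1,2-dichloroethene
Product: 15 (Z)-1-chloronon-1-en-3-yne
Conditions: 14 (5 equiv), Pd(PPh3)4 (5 mol %), CuI (10 mol %), n-BuNH2, Et2O, rt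
Reagents that add atoms: none
Why: Sonogashira coupling of a vinyl chloride activated by the second chlorine; the excess of 14 keeps the reaction at mono-coupling, and the alkene geometry is retained.

Step 9
Reactants: 15 (Z)-1-chloronon-1-en-3-yne
Product: 17 methyl deca-2,4-diynoate, via lithium nona-1,3-diyn-1-ide 16 (not isolated)
Conditions: LiN(iPr)2 (2.2 equiv), THF, −78 °C; then ClCO2Me (excess), −78 °C to 0 °C
Reagents that add atoms: methyl chloroformate, COC(=O)Cl; lithium diisopropylamide, [Li]N(C(C)C)C(C)C (its lithium is found only in 16)
Why: In the Z isomer the vinylic hydrogen is anti to chlorine, so the first equivalent of base effects E2 dehydrochlorination and the second deprotonates the new terminal diyne; the acetylide is then acylated on carbon, a standard ynoate synthesis.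

Step 10
Reactants: 12 benzyl 4,6-bis(benzyloxy)-3-{[3-(tert-butyldimethylsilyloxy)cyclohexa-1,3-dien-1-yl]oxy}-2-pentylbenzoate; 17 methyl deca-2,4-diynoate
Product: 19 benzyl 4,6-bis(benzyloxy)-3-[5-(tert-butyldimethylsilyloxy)-3-(hept-1-yn-1-yl)-2-(methoxycarbonyl)phenoxy]-2-pentylbenzoate, via bicyclo[2.2.2]octadiene adduct 18 (not isolated)
Conditions: 17 (1.5 equiv), BHT (cat.), toluene, sealed tube, 110 °C, then 150 °C
Reagents that add atoms: none
Why: This is an Alder–Rickert reaction, a normal-electron-demand Diels–Alder addition of a cyclohexa-1,3-diene to an alkyne followed by retro-Diels–Alder loss of ethene, the closest known case being 1-alkoxy-3-silyloxycyclohexa-1,3-dienes with acetylenic esters. The diene of 12 is locked s-cis; its silyl enol ether CH terminus (future C5) has the largest HOMO coefficient and bonds to the β-carbon of 17 (future C4a, carrying the heptynyl group), while the aryloxy-bearing terminus (future C8) bonds to the α-carbon (future C8a), so the ester ends up next to the ether carbon. Ring A is closed by an intermolecular suprafacial [4+2] addition that first gives the bicyclo[2.2.2]octa-2,5-diene 18; on further heating the saturated two-carbon bridge leaves as ethene in a retro-[4+2] step driven by aromatisation. Because the aryloxy group sits on a bridgehead of 18 it cannot leave by β-elimination and is retained, which is the reason for using the cyclic diene. The two bridgehead stereocentres of 18 form as a racemate in the only relative configuration the bicycle allows and both disappear on aromatisation, so no stereocontrol is needed. Site selectivity for the 2,3-triple bond over the 4,5-triple bond follows from its direct conjugation with the ester, and regioselectivity from the matched polarisation of the push–pull diene and the ynoate. The benzyl groups of ring B and the silyl enol ether are inert to neutral heating, and the radical inhibitor limits polymerisation of the diyne.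

Step 11
Reactants: 19 benzyl 4,6-bis(benzyloxy)-3-[5-(tert-butyldimethylsilyloxy)-3-(hept-1-yn-1-yl)-2-(methoxycarbonyl)phenoxy]-2-pentylbenzoate
Product: 21 benzyl 4,6-bis(benzyloxy)-3-[(6-hydroxy-1-oxo-3-pentyl-1H-isochromen-8-yl)oxy]-2-pentylbenzoate, via silyl-protected isocoumarin 20 (not isolated)
Conditions: AuCl3 (5 mol %), MeCN, H2O (5 equiv), 50 °C; then Bu4NF, AcOH, THF, 0 °C
Reagents that add atoms: water, O (supplies the C4 hydrogen; its oxygen stays in the lactone carbonyl only if methanol leaves from the hydrated oxocarbenium ion)
Why: π-Acid-catalysed cyclisation of a methyl 2-alkynylbenzoate: the ester carbonyl oxygen attacks the activated pentyl-bearing alkyne carbon 6-endo-dig, the usual mode for alkyl-substituted substrates, water releases methanol from the 1-methoxyisochromenylium ion and protodemetalation gives 20. Fluoride buffered with acetic acid then cleaves the aryl silyl ether without exposing the lactone to base; the benzyl ester is too remote to take part in the cyclisation.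

Step 12
Reactants: 21 benzyl 4,6-bis(benzyloxy)-3-[(6-hydroxy-1-oxo-3-pentyl-1H-isochromen-8-yl)oxy]-2-pentylbenzoate
Product: 22 4,6-dihydroxy-3-[(6-hydroxy-1-oxo-3-pentyl-1H-isochromen-8-yl)oxy]-2-pentylbenzoic acid
Conditions: BCl3 (8 equiv), C6HMe5 (10 equiv), CH2Cl2, −78 °C to −20 °C; then MeOH, −78 °C, aqueous work-up
Reagents that add atoms: none
Why: Lewis-acid debenzylation with a non-basic cation scavenger: BCl3 ionises the two aryl benzyl ethers and, helped by chelation to the freed ortho hydroxyl, the benzyl ester, and pentamethylbenzene traps each benzyl cation by Friedel–Crafts alkylation before it can attack C3' of ring B. The low temperature and absence of hydroxide protect the resorcylic acid from decarboxylation and the lactone from opening.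

## Compound list

1 | olivetol (5-pentylbenzene-1,3-diol) | CCCCCc1cc(O)cc(O)c1 | starting material
2 | 1,3-bis(benzyloxy)-5-pentylbenzene | CCCCCc1cc(OCc2ccccc2)cc(OCc2ccccc2)c1 | intermediate
3 | 1,5-bis(benzyloxy)-2,4-dibromo-3-pentylbenzene | CCCCCc1c(Br)c(OCc2ccccc2)cc(OCc2ccccc2)c1Br | intermediate
4 | [4,6-bis(benzyloxy)-3-bromo-2-pentylphenyl]lithium (not isolated) | [Li]c1c(CCCCC)c(Br)c(OCc2ccccc2)cc1OCc1ccccc1 | intermediate
5 | benzyl 4,6-bis(benzyloxy)-3-bromo-2-pentylbenzoate | CCCCCc1c(Br)c(OCc2ccccc2)cc(OCc2ccccc2)c1C(=O)OCc1ccccc1 | intermediate
6 | benzyl 4,6-bis(benzyloxy)-2-pentyl-3-(4,4,5,5-tetramethyl-1,3,2-dioxaborolan-2-yl)benzoate (not isolated) | CCCCCc1c(B2OC(C)(C)C(C)(C)O2)c(OCc2ccccc2)cc(OCc2ccccc2)c1C(=O)OCc1ccccc1 | intermediate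
7 | benzyl 4,6-bis(benzyloxy)-3-hydroxy-2-pentylbenzoate | CCCCCc1c(O)c(OCc2ccccc2)cc(OCc2ccccc2)c1C(=O)OCc1ccccc1 | intermediate
8 | cyclohexane-1,3-dione | O=C1CCCC(=O)C1 | starting material
9 | 3-chlorocyclohex-2-en-1-one | O=C1C=C(Cl)CCC1 | intermediate
10 | benzyl 4,6-bis(benzyloxy)-3-[(3-oxocyclohex-1-en-1-yl)oxy]-2-pentylbenzoate | CCCCCc1c(OC2=CC(=O)CCC2)c(OCc2ccccc2)cc(OCc2ccccc2)c1C(=O)OCc1ccccc1 | intermediate
11 | lithium dienolate of 10 (lithium 5-aryloxycyclohexa-1,5-dien-1-olate, not isolated) | [Li]OC1=CCCC(Oc2c(OCc3ccccc3)cc(OCc3ccccc3)c(C(=O)OCc3ccccc3)c2CCCCC)=C1 | intermediate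
12 | benzyl 4,6-bis(benzyloxy)-3-{[3-(tert-butyldimethylsilyloxy)cyclohexa-1,3-dien-1-yl]oxy}-2-pentylbenzoate | CC(C)(C)[Si](C)(C)OC1=CCCC(Oc2c(OCc3ccccc3)cc(OCc3ccccc3)c(C(=O)OCc3ccccc3)c2CCCCC)=C1 | intermediate
13 | hept-1-yne | CCCCCC#C | starting material
14 | (Z)-1,2-dichloroethene | Cl/C=C\Cl | starting material
15 | (Z)-1-chloronon-1-en-3-yne | CCCCCC#C/C=C\Cl | intermediate
16 | lithium nona-1,3-diyn-1-ide (not isolated) | [Li]C#CC#CCCCCC | intermediate
17 | methyl deca-2,4-diynoate | CCCCCC#CC#CC(=O)OC | intermediate
18 | benzyl 4,6-bis(benzyloxy)-3-{[5-(tert-butyldimethylsilyloxy)-3-(hept-1-yn-1-yl)-2-(methoxycarbonyl)bicyclo[2.2.2]octa-2,5-dien-1-yl]oxy}-2-pentylbenzoate (racemic, not isolated) | COC(=O)C1=C(C#CCCCCC)C2CCC1(Oc4c(OCc3ccccc3)cc(OCc3ccccc3)c(C(=O)OCc3ccccc3)c4CCCCC)C=C2O[Si](C)(C)C(C)(C)C | intermediate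
19 | benzyl 4,6-bis(benzyloxy)-3-[5-(tert-butyldimethylsilyloxy)-3-(hept-1-yn-1-yl)-2-(methoxycarbonyl)phenoxy]-2-pentylbenzoate | CCCCCC#Cc1cc(O[Si](C)(C)C(C)(C)C)cc(Oc2c(OCc3ccccc3)cc(OCc3ccccc3)c(C(=O)OCc3ccccc3)c2CCCCC)c1C(=O)OC | intermediate
20 | benzyl 4,6-bis(benzyloxy)-3-{[6-(tert-butyldimethylsilyloxy)-1-oxo-3-pentyl-1H-isochromen-8-yl]oxy}-2-pentylbenzoate (not isolated) | CCCCCc1cc2cc(O[Si](C)(C)C(C)(C)C)cc(Oc3c(OCc4ccccc4)cc(OCc4ccccc4)c(C(=O)OCc4ccccc4)c3CCCCC)c2c(=O)o1 | intermediate
21 | benzyl 4,6-bis(benzyloxy)-3-[(6-hydroxy-1-oxo-3-pentyl-1H-isochromen-8-yl)oxy]-2-pentylbenzoate | CCCCCc1cc2cc(O)cc(Oc3c(OCc4ccccc4)cc(OCc4ccccc4)c(C(=O)OCc4ccccc4)c3CCCCC)c2c(=O)o1 | intermediate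
22 | 4,6-dihydroxy-3-[(6-hydroxy-1-oxo-3-pentyl-1H-isochromen-8-yl)oxy]-2-pentylbenzoic acid | CCCCCc1cc2cc(O)cc(Oc3c(O)cc(O)c(C(=O)O)c3CCCCC)c2c(=O)o1 | target

## Step count and risks

Total: 12 steps. Longest linear sequence: 9 steps (1, 2, 3, 4, 6, 7, 10, 11, 12).

**Step 10 (key step).** The diynoate may polymerise thermally or react at its remote triple bond. The diene may isomerise by a 1,5-hydrogen shift or lose its silyl group before it adds, since the β-substituted ynoate reacts only at high temperature. The fallback sets out from 12 and installs the alkyne after ring A is made. Methyl propiolate is brominated (NBS, cat. AgNO3, acetone) to methyl 3-bromoprop-2-ynoate F1, a smaller and more reactive dienophile with the same polarisation. Heating 12 with F1 in toluene should give the bridged bromo adduct F2, which loses ethene to the aryl bromide benzyl 4,6-bis(benzyloxy)-3-[3-bromo-5-(tert-butyldimethylsilyloxy)-2-(methoxycarbonyl)phenoxy]-2-pentylbenzoate F3. Sonogashira coupling of F3 with 13 (PdCl2(PPh3)2, CuI, Et3N, 60 °C) returns to the route at 19.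

**Step 4.** Oxidative addition into the electron-rich C–Br bond between two ortho substituents may be slow, so protodebromination can outrun borylation. The fallback sets out from 3 and puts the oxygen in before the ester by organolithium chemistry. Single exchange (n-BuLi, THF, −78 °C), B(OMe)3, then H2O2/AcOH should give 4,6-bis(benzyloxy)-3-bromo-2-pentylphenol F4. n-BuLi (2.2 equiv, deprotonation then exchange) and CO2 give 4,6-bis(benzyloxy)-3-hydroxy-2-pentylbenzoic acid F5. Selective carboxylate benzylation (BnBr, KHCO3, DMF) returns to the route at 7.

**Step 9.** The lithium diynide may oligomerise on warming, and amine may add to the ynoate during the quench. The fallback sets out from 13 and avoids both the organolithium and a free ynoate ester in amine. 13 is brominated (NBS, cat. AgNO3, acetone) to 1-bromohept-1-yne F6. Cadiot–Chodkiewicz coupling with propiolic acid (CuCl cat., NH2OH·HCl, aq EtNH2, MeOH, 0 °C), whose carboxylate does not accept amines, gives deca-2,4-diynoic acid F7. Esterification (MeI, K2CO3, DMF) returns to the route at 17.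

**Step 11.** The hydrated oxocarbenium ion may open to the aryl ketone (net alkyne hydration) instead of losing methanol, or part of the material may close 5-exo. The fallback sets out from 19 and uses a halonium instead of a metal π-acid. Iodocyclisation (I2, MeCN, rt), in which iodide removes the ester methyl, should give benzyl 4,6-bis(benzyloxy)-3-{[6-(tert-butyldimethylsilyloxy)-4-iodo-1-oxo-3-pentyl-1H-isochromen-8-yl]oxy}-2-pentylbenzoate F8. Reductive deiodination (Pd(OAc)2, PPh3, HCO2H, Et3N, DMF, 60 °C) returns to the route at 20, which is desilylated as in step 11.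

**Step 12.** Cleavage may stop at the hindered benzyl ester, benzyl cations may alkylate C3' of ring B if the scavenger is outcompeted, or CO2 may be lost during an acidic quench. The fallback sets out from 21 and removes the benzyl groups reductively: H2 (1 atm), Pd/C, EtOAc, rt, stopped once the three benzyl groups have been taken off. Hydrogenolysis of benzyl esters and aryl benzyl ethers is expected to be faster than saturation of the trisubstituted C3=C4 enol lactone bond. It arrives directly at 22 and makes no new compound.

## Further compounds

F1 | step 10 | methyl 3-bromoprop-2-ynoate | COC(=O)C#CBr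
F2 | step 10 | benzyl 4,6-bis(benzyloxy)-3-{[3-bromo-5-(tert-butyldimethylsilyloxy)-2-(methoxycarbonyl)bicyclo[2.2.2]octa-2,5-dien-1-yl]oxy}-2-pentylbenzoate (racemic) | COC(=O)C1=C(Br)C2CCC1(Oc4c(OCc3ccccc3)cc(OCc3ccccc3)c(C(=O)OCc3ccccc3)c4CCCCC)C=C2O[Si](C)(C)C(C)(C)C
F3 | step 10 | benzyl 4,6-bis(benzyloxy)-3-[3-bromo-5-(tert-butyldimethylsilyloxy)-2-(methoxycarbonyl)phenoxy]-2-pentylbenzoate | COC(=O)c1c(Br)cc(O[Si](C)(C)C(C)(C)C)cc1Oc1c(OCc2ccccc2)cc(OCc2ccccc2)c(C(=O)OCc2ccccc2)c1CCCCC
F4 | step 4 | 4,6-bis(benzyloxy)-3-bromo-2-pentylphenol | CCCCCc1c(O)c(OCc2ccccc2)cc(OCc2ccccc2)c1Br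
F5 | step 4 | 4,6-bis(benzyloxy)-3-hydroxy-2-pentylbenzoic acid | CCCCCc1c(O)c(OCc2ccccc2)cc(OCc2ccccc2)c1C(=O)O
F6 | step 9 | 1-bromohept-1-yne | CCCCCC#CBr
F7 | step 9 | deca-2,4-diynoic acid | CCCCCC#CC#CC(=O)O
F8 | step 11 | benzyl 4,6-bis(benzyloxy)-3-{[6-(tert-butyldimethylsilyloxy)-4-iodo-1-oxo-3-pentyl-1H-isochromen-8-yl]oxy}-2-pentylbenzoate | CCCCCc1oc(=O)c2c(Oc3c(OCc4ccccc4)cc(OCc4ccccc4)c(C(=O)OCc4ccccc4)c3CCCCC)cc(O[Si](C)(C)C(C)(C)C)cc2c1I
F0 | step 12 | none | none
A1 | alternative 1 | methyl 5-(2-bromo-5-methoxyphenoxy)-2-hydroxy-4-oxo-6-pentylcyclohex-1-ene-1-carboxylate (racemic, trans; one enantiomer drawn, enol form) | CCCCC[C@@H]1[C@@H](Oc2cc(OC)ccc2Br)C(=O)CC(O)=C1C(=O)OC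
A2 | alternative 1 | (Z)-3-(2-bromo-5-methoxyphenoxy)non-3-en-2-one | CCCCC/C=C(\Oc1cc(OC)ccc1Br)C(C)=O
A3 | alternative 1 | dimethyl malonate | COC(=O)CC(=O)OC
A4 | alternative 2 | methyl 3-[(6-hydroxy-1-oxo-3-pentyl-1H-isochromen-8-yl)oxy]-4,6-dimethoxy-2-pentylbenzoate | CCCCCc1cc2cc(O)cc(Oc3c(OC)cc(OC)c(C(=O)OC)c3CCCCC)c2c(=O)o1
A5 | alternative 2 | methyl 3-{[(1E)-3-methoxy-1-(4-methyl-2-oxo-6-pentyl-2H-pyran-3-yl)-3-oxoprop-1-en-1-yl]oxy}-4,6-dimethoxy-2-pentylbenzoate | CCCCCc1cc(C)c(/C(Oc2c(OC)cc(OC)c(C(=O)OC)c2CCCCC)=C\C(=O)OC)c(=O)o1
A6 | alternative 3 | methyl 3-(2-bromo-5-methoxyphenoxy)-6-hydroxy-4-methoxy-2-pentylbenzoate | CCCCCc1c(Oc2cc(OC)ccc2Br)c(OC)cc(O)c1C(=O)OC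
A7 | alternative 3 | {[(1Z,3Z)-4-(2-bromo-5-methoxyphenoxy)-1,3-dimethoxybuta-1,3-dien-1-yl]oxy}(trimethyl)silane | C[Si](C)(C)O/C(OC)=C\C(OC)=C\Oc1cc(OC)ccc1Br
A8 | alternative 3 | methyl oct-2-ynoate | CCCCCC#CC(=O)OC
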